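The earlier runs and the new flask stem from a simulated flask for an exercise.

The ratio c(Q)/(c(E)·c(J)) on a plateau is what we carry here, with c(J) counted as the J still free once Z has taken one J each. That share for Z is an assumption, and we test it below.

| flask | E | J | Z | D | remark | time |
|---|---|---|---|---|---|---|
| gamma | 0.30 M | 0.50 equiv | 0.20 equiv | 0.1 mol% | the very flask that is asked about, followed so far |  |
| alpha | 0.30 M | 0.34 equiv | 0.20 equiv | 0.1 mol% | run made earlier |  |
| flask | 0.30 M | 0.500 equiv | 0.200 equiv | 0.1 mol% |  | 10 d |

| run | time / d | E / % | Q / % |
|---|---|---|---|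
| gamma | 0.250 | 75.3 | 24.1 |
| gamma | 0.417 | 72.8 | 26.4 |
| gamma | 0.625 | 74.5 | 24.1 |
| gamma | 1.04 | 74.6 | 23.0 |
| gamma | 1.67 | 73.0 | 23.7 |
| gamma | 3.00 | 76.2 | 25.0 |
| alpha | 0.625 | 87.7 | 10.7 |
| alpha | 2.08 | 88.6 | 11.7 |
| alpha | 4.00 | 87.2 | 13.0 |
| alpha | 5.00 | 86.8 | 13.0 |
| alpha | 8.00 | 87.8 | 13.3 |
| alpha | 10.0 | 87.8 | 11.2 |

(scatter of a reading: 1 percentage point)

- the numbers in the tables scatter with a standard deviation of 1 percentage point
- the reaction counts as stopped when no species that holds the E changes by six tenths of a point or more over the second half of the time

* the state of affairs at 10 d: stopped, and by what, or still going (forward and back rates have come level / J has run out first / it is still moving / all of E has reacted / no working catalyst is left)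
* conversion of E at 10 d
* amount of Q at 10 d, in percent of the E charged
* amount of Q if the flask were left three thousand times as long, in percent of the E charged

Gamma is the flask asked about, so we first ask whether its curve may be replaced by its mean. Its first 3 Q readings average 24.9% and its last 3 average 23.9%. That gap of 0.97 percentage points is smaller than the scatter of one reading, so we use the mean, whose error is 0.41 points.

Which number must be known well? In gamma, E averages 74.4%, so that error is 0.551% of it. Q averages 24.4%, so the error is 1.68%. Free J is a small difference, 5.62% of the E charged, so the error is 7.30%, and the charges of J and Z enter it point for point. In alpha, free J is 1.85%, and the error grows to 22.2%.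

Now the number. The plateau quotient, Q over E times free J (the equilibrium constant, if the plateau is an equilibrium), reads 19.5 M⁻¹ in gamma and 25.0 M⁻¹ in alpha. Without Z's share of J, gamma's reading would be twice alpha's. Our reckoning for gamma at the asked time is its mean: Q 24.4%, and conversion 24.4% through Q or 25.6% through E.

The forecast says: forward and back rates have come level, conversion 24.8% (23.5% to 26.5%), Q 24.4% (23.3% to 25.5%), and Q 24.6% at the long time (23.3% to 30%). Its ground is a quotient “roughly constant within scatter, which points to equilibrium”.

The flask gives: forward and back rates have come level, conversion 24.8%, Q 24.8% at 10 d, and Q 24.8% at the long time.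

    Z → L (k = 2.40 × 10⁻⁷ s⁻¹)
    E + J + D ⇌ D + Q (K = 21.0 M⁻¹, k = 21.0 M⁻² s⁻¹)
    Z + J + D → D + X (k = 96.0 M⁻² s⁻¹)

In the flask, Z stands at 0% of its charge at the end and J at 10%. Now take a neighbour flask charged with 0.0500 equiv of Z, which leaves 0.450 equiv of J for E on our count. We solve the plateau quotient 19.5 M⁻¹ for Q, with E and free J both shrinking as Q grows, and get 35.5%. That neighbour flask ends at 36.1% of Q, with 18% of its J still there.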